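**Plan**

- Retrosynthesis: the side chain is cut at the sp3–sp2 bond between its second and third carbon (B-alkyl Suzuki–Miyaura), giving vinyl carbinol 5 and the C19 (E)-alkenyl iodide 10. Compound 5 goes back to hydroxy aldehyde 4 (methylenation), and the ring of 4 is cut at CH2–C(CH3)2 and at CH–C(OH).
- Enabling feature: the ring arc C(OH)(CH3)–CH2–CH2–CH2 is 1-methylcyclobutanol opened at its carbinol–CH2 bond, and the other two ring carbons, C(CH3)2–CH, are the C=C of prenal. The hydroxyl is β to the exocyclic carbon, an aldol relationship.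
- Forward: the only ring arises in step 1 (one flask: radical C–C bond, then enamine aldol C–C bond); methylenation follows; iodide 10 is made in two steps from farnesyl bromide; hydroboration and Suzuki coupling join the chain last.
- Stereochemistry: both ring centres come from the (S)-proline-controlled aldol closure (hydroxyl trans to the chain carbon, 1S,2S) and are not touched again. Two E alkenes come from (2E,6E)-farnesyl bromide, the third from syn hydrozirconation with iodinolysis and coupling under retention.

Key step: step 1

Remark on the chemistry: commercial (2E,6E)-farnesyl bromide is assumed to be geometrically pure, so no isomer separation is planned.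

**Step 1**
Reactants: 1 1-methylcyclobutan-1-ol; 2 3-methylbut-2-enal (prenal)
Product: 4 (1S,2S)-2-hydroxy-2,6,6-trimethylcyclohexane-1-carbaldehyde, via keto aldehyde 3 (not isolated)
Conditions: [Ir(dF(CF3)ppy)2(5,5'-d(CF3)bpy)]PF6 (2 mol%), Bu4N[O2P(OBu)2] (25 mol%), 2 (4 equiv), PhCF3, degassed, blue LEDs, rt; then light off, volatiles removed in vacuo, (S)-proline (30 mol%), CH2Cl2, rt
Reagents that add atoms: none
Why: Proposed new method: the excited trivalent iridium complex and the phosphate base remove the hydroxyl hydrogen of 1 by proton-coupled electron transfer, the strained cyclobutyloxyl radical opens by β-scission to the 4-oxopentyl radical, this nucleophilic radical adds to the β-carbon of 2 (bond CH2–C(CH3)2), and reduction by divalent iridium with protonation gives 3. (S)-Proline then converts the aldehyde of 3 into its E-enamine, which attacks the methyl ketone (bond CH–C(OH)) and is hydrolysed to 4. The closest known reaction types are the photocatalytic ring-opening Giese addition and ring expansion of cycloalkanols with electron-poor alkenes and the proline-catalysed enolexo aldolization of 1,7-dicarbonyl compounds; their union in one flask on a doubly β-substituted enal and a ketone acceptor next to a quaternary carbon is new. The only ring closes in the 6-(enolexo)-exo-trig mode through a chair in which the carboxylic acid of the enamine is hydrogen-bonded to the ketone oxygen, so that oxygen and enamine carbon are gauche and both equatorial on the forming ring; this sets the carbinol centre with hydroxyl trans to formyl. The (S)-configured pyrrolidine carboxylic acid lets the ketone approach only one face of the enamine and so should set the formyl-bearing centre and the absolute sense (1S,2S), in line with aldol reactions of aldehyde enamines of (S)-proline. Needed are β-attack of a primary radical on a hindered acceptor (excess 2, a solvent without weak C–H bonds and the irreversible strain-releasing scission secure it), trans over cis closure (the quaternary carbon enforces the E-enamine, which reaches the hydrogen-bonded chair only in the trans-fused array) and no dehydration (neutral medium, room temperature, 4 taken on at once).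

**Step 2**
Reactants: 4 (1S,2S)-2-hydroxy-2,6,6-trimethylcyclohexane-1-carbaldehyde
Product: 5 (1S,2S)-2-ethenyl-1,3,3-trimethylcyclohexan-1-ol
Conditions: Ph3PCH3Br (2.3 equiv), KN(SiMe3)2 (2.2 equiv), THF, −78 to 0 °C
Reagents that add atoms: methyltriphenylphosphonium bromide, C[P+](c1ccccc1)(c1ccccc1)c1ccccc1.[Br-]
Why: Wittig methylenation with the non-stabilised ylide, which should add to the aldehyde faster than it removes the hindered α-hydrogen and is too weak a base to ionise the tertiary hydroxyl, so both stereocentres are carried through.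

**Step 3**
Reactants: 6 (2E,6E)-1-bromo-3,7,11-trimethyldodeca-2,6,10-triene (farnesyl bromide)
Product: 8 (6E,10E)-2,6,10-trimethylhexadeca-2,6,10-trien-14-yne, via lithium acetylide 7 (not isolated)
Conditions: propargyl bromide (1.5 equiv), n-BuLi (3.0 equiv), TMEDA, Et2O/hexane, −78 °C; then 6, −78 to 0 °C; then MeI, DMPU, 0 °C to rt
Reagents that add atoms: 3-bromoprop-1-yne (propargyl bromide), C#CCBr; iodomethane, [CH3]I
Why: The propargylic carbanion of 1,3-dilithiopropyne displaces the primary allylic bromide in an SN2 alkylation that leaves the E alkenes untouched, and the remaining lithium acetylide 7 is C-methylated by iodomethane once DMPU is added (acetylide alkylation).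

**Step 4**
Reactants: 8 (6E,10E)-2,6,10-trimethylhexadeca-2,6,10-trien-14-yne
Product: 10 (6E,10E,14E)-15-iodo-2,6,10-trimethylhexadeca-2,6,10,14-tetraene, via alkenylzirconocene chloride 9 (not isolated)
Conditions: Cp2Zr(H)Cl (1.5 equiv), THF, 50 °C; then I2, 0 °C
Reagents that add atoms: iodine, [I][I]
Why: Hydrozirconation adds Zr–H syn across the alkyne and, with excess Cp2Zr(H)Cl and gentle heating, equilibrates zirconium onto the less hindered methyl-bearing carbon, and iodinolysis of the C–Zr bond with retention gives the E iodide (hydrozirconation–iodination), the trisubstituted alkenes being inert.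

**Step 5**
Reactants: 5 (1S,2S)-2-ethenyl-1,3,3-trimethylcyclohexan-1-ol; 10 (6E,10E,14E)-15-iodo-2,6,10-trimethylhexadeca-2,6,10,14-tetraene
Product: 12 (1S,2S)-1,3,3-trimethyl-2-[(3E,7E,11E)-3,8,12,16-tetramethylheptadeca-3,7,11,15-tetraen-1-yl]cyclohexan-1-ol, via B-alkyl borane 11 (not isolated)
Conditions: 9-BBN (2.2 equiv), THF, rt; then 10, PdCl2(dppf) (5 mol%), AsPh3 (10 mol%), Cs2CO3, DMF/H2O, rt
Reagents that add atoms: none
Why: Anti-Markovnikov hydroboration of the monosubstituted alkene with 9-BBN gives the primary borane, and B-alkyl Suzuki–Miyaura coupling at zerovalent palladium joins it to the alkenyl iodide with retention of the E geometry, leaving both stereocentres and the hindered tertiary hydroxyl untouched (any B–O bond at the carbinol is cleaved by the aqueous base).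

**Compound list**

1 | 1-methylcyclobutan-1-ol | CC1(O)CCC1 | starting material
2 | 3-methylbut-2-enal (prenal) | CC(C)=CC=O | starting material
3 | 3,3-dimethyl-7-oxooctanal | CC(=O)CCCC(C)(C)CC=O | intermediate
4 | (1S,2S)-2-hydroxy-2,6,6-trimethylcyclohexane-1-carbaldehyde | O=C[C@H]1C(C)(C)CCC[C@]1(C)O | intermediate
5 | (1S,2S)-2-ethenyl-1,3,3-trimethylcyclohexan-1-ol | C=C[C@H]1C(C)(C)CCC[C@]1(C)O | intermediate
6 | (2E,6E)-1-bromo-3,7,11-trimethyldodeca-2,6,10-triene (farnesyl bromide) | CC(C)=CCC/C(C)=C/CC/C(C)=C/CBr | starting material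
7 | [(5E,9E)-6,10,14-trimethylpentadeca-5,9,13-trien-1-yn-1-yl]lithium | CC(C)=CCC/C(C)=C/CC/C(C)=C/CCC#C[Li] | intermediate
8 | (6E,10E)-2,6,10-trimethylhexadeca-2,6,10-trien-14-yne | CC(C)=CCC/C(C)=C/CC/C(C)=C/CCC#CC | intermediate
9 | chlorobis(cyclopentadienyl)[(2E,6E,10E)-7,11,15-trimethylhexadeca-2,6,10,14-tetraen-2-yl]zirconium (rings drawn σ-bound) | CC(C)=CCC/C(C)=C/CC/C(C)=C/CC/C=C(\C)[Zr](Cl)(C1C=CC=C1)C1C=CC=C1 | intermediate
10 | (6E,10E,14E)-15-iodo-2,6,10-trimethylhexadeca-2,6,10,14-tetraene | CC(C)=CCC/C(C)=C/CC/C(C)=C/CC/C=C(\C)I | intermediate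
11 | 9-{2-[(1S,2S)-2-hydroxy-2,6,6-trimethylcyclohexyl]ethyl}-9-borabicyclo[3.3.1]nonane | C1CCC2CCCC1B2CC[C@H]1C(C)(C)CCC[C@]1(C)O | intermediate
12 | (1S,2S)-1,3,3-trimethyl-2-[(3E,7E,11E)-3,8,12,16-tetramethylheptadeca-3,7,11,15-tetraen-1-yl]cyclohexan-1-ol | CC(C)=CCC/C(C)=C/CC/C(C)=C/CC/C=C(\C)CC[C@H]1C(C)(C)CCC[C@]1(C)O | target

**Totals**

Total step count: 5. Longest linear sequence: 3 steps (steps 1, 2 and 5 from 1 and 2; equally steps 3, 4 and 5 from 6).

**Steps most likely to fail**

Step 1 (proposed new method). The primary 4-oxopentyl radical may be consumed by an internal 1,5-hydrogen shift or by hydrogen abstraction from 2 before it adds to the doubly substituted β-carbon, and the aldehyde may be degraded under irradiation. The fallback uses known chemistry, sets out from 2 and returns at 3. Commercial 2-(3-chloropropyl)-2-methyl-1,3-dioxolane (CC1(CCCCl)OCCO1) is converted with Mg in THF into [3-(2-methyl-1,3-dioxolan-2-yl)propyl]magnesium chloride F1. F1 is added to 2 with CuBr·SMe2 (5 mol%), Me3SiCl and DMPU in THF at −78 °C (copper-catalysed, silyl-accelerated conjugate addition) to give trimethyl{[3,3-dimethyl-6-(2-methyl-1,3-dioxolan-2-yl)hex-1-en-1-yl]oxy}silane F2. Aqueous HCl in THF hydrolyses the enol ether and the ketal to 3, which is isolated and closed to 4 with (S)-proline in CH2Cl2 as in the second stage of step 1.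

Step 4. Incomplete equilibration of the two regioisomeric alkenylzirconium species would carry the 14-iodo isomer into the coupling. The fallback fixes the regiochemistry with silicon; it sets out from 6 and returns at 10. Compound 6 is alkylated with the lithium derivative of 1-(trimethylsilyl)propyne (n-BuLi, THF, −78 °C) to give trimethyl[(5E,9E)-6,10,14-trimethylpentadeca-5,9,13-trien-1-yn-1-yl]silane F3. i-Bu2AlH in heptane adds H–Al with aluminium on the silicon-bearing carbon and net trans geometry to give bis(2-methylpropyl)[(1E,5E,9E)-6,10,14-trimethyl-1-(trimethylsilyl)pentadeca-1,5,9,13-tetraen-1-yl]alumane F4. MeLi followed by MeI replaces aluminium by methyl with retention to give trimethyl[(2E,6E,10E)-7,11,15-trimethylhexadeca-2,6,10,14-tetraen-2-yl]silane F5. N-Iodosuccinimide in MeCN/ClCH2CN then effects ipso-iododesilylation with retention to 10.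

Step 2. The ylide may act as a base, causing epimerization at the formyl-bearing carbon or retro-aldol opening and dehydration of the β-hydroxy aldehyde. The fallback masks the carbinol and transfers the methylene with a non-basic reagent; it sets out from 4 and returns at 5. Compound 4 is silylated with N-(trimethylsilyl)imidazole to (1S,2S)-2,6,6-trimethyl-2-[(trimethylsilyl)oxy]cyclohexane-1-carbaldehyde F6, which cannot undergo retro-aldol cleavage. Petasis methylenation with Cp2TiMe2 (toluene, 65 °C) gives {[(1S,2S)-2-ethenyl-1,3,3-trimethylcyclohexyl]oxy}trimethylsilane F7, and Bu4NF in THF frees 5.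

**Further compounds**

F1 | step 1 | [3-(2-methyl-1,3-dioxolan-2-yl)propyl]magnesium chloride | CC1(CCC[Mg]Cl)OCCO1
F2 | step 1 | trimethyl{[3,3-dimethyl-6-(2-methyl-1,3-dioxolan-2-yl)hex-1-en-1-yl]oxy}silane | C[Si](C)(C)OC=CC(C)(C)CCCC1(C)OCCO1
F3 | step 4 | trimethyl[(5E,9E)-6,10,14-trimethylpentadeca-5,9,13-trien-1-yn-1-yl]silane | CC(C)=CCC/C(C)=C/CC/C(C)=C/CCC#C[Si](C)(C)C
F4 | step 4 | bis(2-methylpropyl)[(1E,5E,9E)-6,10,14-trimethyl-1-(trimethylsilyl)pentadeca-1,5,9,13-tetraen-1-yl]alumane | CC(C)=CCC/C(C)=C/CC/C(C)=C/CC/C=C(\[Al](CC(C)C)CC(C)C)[Si](C)(C)C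
F5 | step 4 | trimethyl[(2E,6E,10E)-7,11,15-trimethylhexadeca-2,6,10,14-tetraen-2-yl]silane | CC(C)=CCC/C(C)=C/CC/C(C)=C/CC/C=C(\C)[Si](C)(C)C
F6 | step 2 | (1S,2S)-2,6,6-trimethyl-2-[(trimethylsilyl)oxy]cyclohexane-1-carbaldehyde | O=C[C@H]1C(C)(C)CCC[C@]1(C)O[Si](C)(C)C
F7 | step 2 | {[(1S,2S)-2-ethenyl-1,3,3-trimethylcyclohexyl]oxy}trimethylsilane | C=C[C@H]1C(C)(C)CCC[C@]1(C)O[Si](C)(C)C
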